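**Strategy.** The molecule is cut at the single C2–C1' bond that joins the chromanone (rings A and C) to the syringyl ring B. C2 is an sp3 benzylic carbon beta to the C4 ketone, so in the precursor it is the electrophilic beta-carbon of a flat 5,7-bis(benzyloxy)chromone. One rhodium-catalysed asymmetric 1,4-addition of an arylboronic acid forms this bond and sets C2 (S) without touching the pyranone ring. The boronic acid already carries the complete threo (7R,8R) aryl glycerol ether, silyl-protected, built on ring B by phenol O-alkylation and an auxiliary-controlled syn glycolate aldol. Desilylation and hydrogenolysis then finish the synthesis.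

Key step: step 9

Numbering: flavanone numbering for rings A and C, primes for ring B, C7/C8/C9 for the glycerol chain, ring D for the 4-hydroxyphenyl ring.

Assumption: the chiral diene is taken to select the same enone face on the chromone as on 2-cyclohexenone, which makes (1S,4S)-2,5-diphenylbicyclo[2.2.2]octa-2,5-diene ((S,S)-Ph-bod) the ligand for 2S; a trial with phenylboronic acid fixes this beforehand, and the (R,R) ligand is used if the sense is opposite.

**Route**

Step 1
Reactants: 1 4-bromo-2,6-dimethoxyphenol; 2 ethyl bromoacetate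
Product: 4 (4-bromo-2,6-dimethoxyphenoxy)acetic acid, via ethyl ester 3 (not isolated)
Conditions: K2CO3, MeCN, 70 °C; then 2 M NaOH (aq), rt; then HCl to pH 2
Reagents that add atoms: sodium hydroxide, [Na+].[OH-] (hydroxyl oxygen of the acid)
Why: Williamson ether synthesis of the phenoxide on the primary alpha-bromo ester followed by saponification in the same pot should give the aryloxyacetic acid, the aryl bromide being inert and no stereocentre being involved.

Step 2
Reactants: 4 (4-bromo-2,6-dimethoxyphenoxy)acetic acid; 5 (S)-4-benzyl-2-oxazolidinone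
Product: 7 (S)-4-benzyl-3-[(4-bromo-2,6-dimethoxyphenoxy)acetyl]-2-oxazolidinone, via mixed pivalic anhydride 6 (not isolated)
Conditions: t-BuCOCl, Et3N, THF, −20 °C; then LiCl and the oxazolidinone, −20 °C to rt
Reagents that add atoms: none
Why: N-acylation through a pivaloyl mixed anhydride with LiCl/Et3N activation should deliver the imide because the oxazolidinone attacks the unhindered aryloxyacetyl carbonyl, without any strong base.

Step 3
Reactants: 7 (S)-4-benzyl-3-[(4-bromo-2,6-dimethoxyphenoxy)acetyl]-2-oxazolidinone; 8 4-(benzyloxy)benzaldehyde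
Product: 11 (S)-4-benzyl-3-[(2S,3R)-3-[4-(benzyloxy)phenyl]-2-(4-bromo-2,6-dimethoxyphenoxy)-3-hydroxypropanoyl]-2-oxazolidinone, via Z boron enolate 9 (not isolated), via boron aldolate 10 (not isolated)
Conditions: Bu2BOTf, i-Pr2NEt, CH2Cl2, −78 to 0 °C; aldehyde, −78 to 0 °C; then pH 7 buffer, MeOH, 30% H2O2, 0 °C
Reagents that add atoms: none
Why: In this Evans syn aldol, soft enolisation gives the Z dibutylboron enolate, which should react through a closed Zimmerman–Traxler chair on the face away from the auxiliary benzyl group, forming C7–C8 and setting both centres as the (2S,3R) syn adduct that maps onto 7R,8R.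

Step 4
Reactants: 11 syn aldol adduct
Product: 12 (1R,2R)-1-[4-(benzyloxy)phenyl]-2-(4-bromo-2,6-dimethoxyphenoxy)propane-1,3-diol
Conditions: NaBH4, THF/H2O 4:1, 0 °C to rt
Reagents that add atoms: none
Why: Borohydride reductive cleavage of the N-acyl oxazolidinone should give the primary alcohol and return the auxiliary under conditions too mild for retro-aldol, epimerisation or attack on the aryl bromide.

Step 5
Reactants: 12 (1R,2R)-diol
Product: 13 (1R,2R)-1-[4-(benzyloxy)phenyl]-2-(4-bromo-2,6-dimethoxyphenoxy)-1,3-bis(tert-butyldimethylsilyloxy)propane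
Conditions: TBSOTf, 2,6-lutidine, CH2Cl2, −40 to 0 °C
Reagents that add atoms: tert-butyldimethylsilyl triflate, CC(C)(C)[Si](C)(C)OS(=O)(=O)C(F)(F)F
Why: Silyl ether formation with the reactive triflate should cap both the primary and the hindered benzylic hydroxyl, removing acidic protons before the organolithium step and preventing the diol from esterifying the later boronic acid.

Step 6
Reactants: 13 bis-silylated aryl bromide
Product: 16 4-{[(1R,2R)-1-[4-(benzyloxy)phenyl]-1,3-bis(tert-butyldimethylsilyloxy)propan-2-yl]oxy}-3,5-dimethoxyphenylboronic acid, via aryllithium 14 (not isolated), via lithium triisopropoxyborate 15 (not isolated)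
Conditions: B(O-i-Pr)3, n-BuLi, THF/toluene, −78 °C (in situ quench); then dilute aq. HCl to pH 5–6, 0 °C
Reagents that add atoms: triisopropyl borate, CC(C)OB(OC(C)C)OC(C)C; water, O
Why: Bromine–lithium exchange with in situ borate trapping should intercept the aryllithium at −78 °C before it can attack benzyl or silyl ethers, and mild hydrolysis of the ate complex gives the boronic acid.

Step 7
Reactants: 17 2,4,6-trihydroxyacetophenone
Product: 18 1-[2,4-bis(benzyloxy)-6-hydroxyphenyl]ethan-1-one
Conditions: BnBr (2.05 equiv), K2CO3, DMF, rt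
Reagents that add atoms: benzyl bromide, BrCc1ccccc1
Why: Williamson O-benzylation with two equivalents should leave the one hydroxyl that is hydrogen-bonded to the acetyl carbonyl, since it is the least nucleophilic.

Step 8
Reactants: 18 1-[2,4-bis(benzyloxy)-6-hydroxyphenyl]ethan-1-one
Product: 20 5,7-bis(benzyloxy)-4H-chromen-4-one, via enaminone 19 (not isolated)
Conditions: Me2NCH(OMe)2, toluene, 100 °C; evaporate; then 2 M HCl (aq), CH2Cl2, 40 °C
Reagents that add atoms: N,N-dimethylformamide dimethyl acetal, COC(OC)N(C)C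
Why: Condensation of the acetyl methyl group with the formamide acetal gives the enaminone, and acid-promoted addition of the phenol to its beta-carbon with loss of dimethylamine should close the pyranone, which is the standard enaminone chromone synthesis.

Step 9
Reactants: 16 side-chain-bearing arylboronic acid; 20 5,7-bis(benzyloxy)-4H-chromen-4-one
Product: 21 (2S)-5,7-bis(benzyloxy)-2-[4-{[(1R,2R)-1-[4-(benzyloxy)phenyl]-1,3-bis(tert-butyldimethylsilyloxy)propan-2-yl]oxy}-3,5-dimethoxyphenyl]chroman-4-one
Conditions: [RhCl(C2H4)2]2 (2.5 mol %), (S,S)-Ph-bod (5.5 mol %), K3PO4 (0.3 equiv), toluene/H2O 10:1, 50 °C; chromone in excess (2 equiv)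
Reagents that add atoms: none
Why: This is a Hayashi–Miyaura asymmetric 1,4-addition of the kind already practised on chromones: the boronic acid transmetalates to the hydroxo-rhodium–diene complex (monovalent rhodium throughout), the chromone C2=C3 bond binds and inserts into the aryl–rhodium bond so that C1' is delivered to C2, and water protonates the resulting oxa-pi-allyl rhodium enolate at C3, releasing the flavanone and regenerating Rh–OH. No ring is formed; the existing pyranone is only saturated across C2–C3. The new stereocentre C2 is set by the C2-symmetric chiral diene alone (catalyst control), the (S,S) ligand being expected to expose the chromone face that leads to 2S, while the remote C7 and C8 centres play no part. The step needs enantioface selectivity at C2 and clean 1,4-addition without later retro-oxa-Michael opening to the 2'-hydroxychalcone; the boronic acid has hydrogen at both positions ortho to boron and is electron-rich, so transmetalation should be fast, all hydroxyls are masked as silyl or benzyl ethers, the 5-benzyloxy group cannot chelate the metal, and near-neutral aqueous conditions with substoichiometric K3PO4 should protonate the enolate before the ring can open. The cheap chromone is used in excess so that the aryl–rhodium species is captured before protodeboronation.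

Step 10
Reactants: 21 fully protected (2S)-flavanone
Product: 22 (2S)-5,7-bis(benzyloxy)-2-[4-{[(1R,2R)-1-[4-(benzyloxy)phenyl]-1,3-dihydroxypropan-2-yl]oxy}-3,5-dimethoxyphenyl]chroman-4-one
Conditions: HF·pyridine, pyridine, THF, 0 °C to rt
Reagents that add atoms: none
Why: Fluoride-mediated silyl ether cleavage under pyridine-buffered, slightly acidic conditions should free both hydroxyls without the base-induced flavanone–chalcone ring opening that would erode C2, and benzyl ethers, C7 and C8 are untouched.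

Step 11
Reactants: 22 tri-O-benzyl flavanone diol
Product: 23 (2S)-5,7-dihydroxy-2-[4-{[(1R,2R)-1,3-dihydroxy-1-(4-hydroxyphenyl)propan-2-yl]oxy}-3,5-dimethoxyphenyl]chroman-4-one (target CNP0263993.1)
Conditions: H2 (1 atm), 10% Pd/C, EtOAc/MeOH, rt, stopped at full debenzylation
Reagents that add atoms: none
Why: Catalytic hydrogenolysis should cleave the three aryl benzyl ethers much faster than the benzylic C7–OH and C2–O1 bonds under neutral conditions at atmospheric pressure, leaving all three stereocentres unchanged.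

**Compound list**

1 | 4-bromo-2,6-dimethoxyphenol | COc1cc(Br)cc(OC)c1O | starting material
2 | ethyl bromoacetate | CCOC(=O)CBr | starting material
3 | ethyl (4-bromo-2,6-dimethoxyphenoxy)acetate (not isolated) | CCOC(=O)COc1c(OC)cc(Br)cc1OC | intermediate
4 | (4-bromo-2,6-dimethoxyphenoxy)acetic acid | COc1cc(Br)cc(OC)c1OCC(=O)O | intermediate
5 | (S)-4-benzyl-2-oxazolidinone | O=C1OC[C@H](Cc2ccccc2)N1 | starting material
6 | (4-bromo-2,6-dimethoxyphenoxy)acetic pivalic anhydride (not isolated) | COc1cc(Br)cc(OC)c1OCC(=O)OC(=O)C(C)(C)C | intermediate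
7 | (S)-4-benzyl-3-[(4-bromo-2,6-dimethoxyphenoxy)acetyl]-2-oxazolidinone | O=C1OC[C@H](Cc2ccccc2)N1C(=O)COc1c(OC)cc(Br)cc1OC | intermediate
8 | 4-(benzyloxy)benzaldehyde | O=Cc1ccc(OCc2ccccc2)cc1 | starting material
9 | Z dibutylboron enolate of 7 (not isolated) | CCCCB(CCCC)O/C(=C\Oc1c(OC)cc(Br)cc1OC)N1C(=O)OC[C@@H]1Cc1ccccc1 | intermediate
10 | dibutylboron aldolate of 11 (not isolated) | COc1cc(Br)cc(OC)c1O[C@H](C(=O)N1C(=O)OC[C@@H]1Cc1ccccc1)[C@H](OB(CCCC)CCCC)c1ccc(OCc2ccccc2)cc1 | intermediate
11 | (S)-4-benzyl-3-[(2S,3R)-3-[4-(benzyloxy)phenyl]-2-(4-bromo-2,6-dimethoxyphenoxy)-3-hydroxypropanoyl]-2-oxazolidinone | COc1cc(Br)cc(OC)c1O[C@H](C(=O)N1C(=O)OC[C@@H]1Cc1ccccc1)[C@H](O)c1ccc(OCc2ccccc2)cc1 | intermediate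
12 | (1R,2R)-1-[4-(benzyloxy)phenyl]-2-(4-bromo-2,6-dimethoxyphenoxy)propane-1,3-diol | COc1cc(Br)cc(OC)c1O[C@H](CO)[C@H](O)c1ccc(OCc2ccccc2)cc1 | intermediate
13 | (1R,2R)-1-[4-(benzyloxy)phenyl]-2-(4-bromo-2,6-dimethoxyphenoxy)-1,3-bis(tert-butyldimethylsilyloxy)propane | COc1cc(Br)cc(OC)c1O[C@H](CO[Si](C)(C)C(C)(C)C)[C@H](O[Si](C)(C)C(C)(C)C)c1ccc(OCc2ccccc2)cc1 | intermediate
14 | aryllithium from 13 (not isolated) | COc1cc([Li])cc(OC)c1O[C@H](CO[Si](C)(C)C(C)(C)C)[C@H](O[Si](C)(C)C(C)(C)C)c1ccc(OCc2ccccc2)cc1 | intermediate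
15 | lithium aryl(triisopropoxy)borate (not isolated) | COc1cc([B-](OC(C)C)(OC(C)C)OC(C)C)cc(OC)c1O[C@H](CO[Si](C)(C)C(C)(C)C)[C@H](O[Si](C)(C)C(C)(C)C)c1ccc(OCc2ccccc2)cc1.[Li+] | intermediate
16 | 4-{[(1R,2R)-1-[4-(benzyloxy)phenyl]-1,3-bis(tert-butyldimethylsilyloxy)propan-2-yl]oxy}-3,5-dimethoxyphenylboronic acid | COc1cc(B(O)O)cc(OC)c1O[C@H](CO[Si](C)(C)C(C)(C)C)[C@H](O[Si](C)(C)C(C)(C)C)c1ccc(OCc2ccccc2)cc1 | intermediate
17 | 2,4,6-trihydroxyacetophenone | CC(=O)c1c(O)cc(O)cc1O | starting material
18 | 1-[2,4-bis(benzyloxy)-6-hydroxyphenyl]ethan-1-one | CC(=O)c1c(O)cc(OCc2ccccc2)cc1OCc1ccccc1 | intermediate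
19 | (E)-1-[2,4-bis(benzyloxy)-6-hydroxyphenyl]-3-(dimethylamino)prop-2-en-1-one (not isolated) | CN(C)/C=C/C(=O)c1c(O)cc(OCc2ccccc2)cc1OCc1ccccc1 | intermediate
20 | 5,7-bis(benzyloxy)-4H-chromen-4-one | O=c1ccoc2cc(OCc3ccccc3)cc(OCc3ccccc3)c12 | intermediate
21 | (2S)-5,7-bis(benzyloxy)-2-[4-{[(1R,2R)-1-[4-(benzyloxy)phenyl]-1,3-bis(tert-butyldimethylsilyloxy)propan-2-yl]oxy}-3,5-dimethoxyphenyl]chroman-4-one | COc1cc([C@@H]2CC(=O)c3c(OCc4ccccc4)cc(OCc4ccccc4)cc3O2)cc(OC)c1O[C@H](CO[Si](C)(C)C(C)(C)C)[C@H](O[Si](C)(C)C(C)(C)C)c1ccc(OCc2ccccc2)cc1 | intermediate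
22 | (2S)-5,7-bis(benzyloxy)-2-[4-{[(1R,2R)-1-[4-(benzyloxy)phenyl]-1,3-dihydroxypropan-2-yl]oxy}-3,5-dimethoxyphenyl]chroman-4-one | COc1cc([C@@H]2CC(=O)c3c(OCc4ccccc4)cc(OCc4ccccc4)cc3O2)cc(OC)c1O[C@H](CO)[C@H](O)c1ccc(OCc2ccccc2)cc1 | intermediate
23 | (2S)-5,7-dihydroxy-2-[4-{[(1R,2R)-1,3-dihydroxy-1-(4-hydroxyphenyl)propan-2-yl]oxy}-3,5-dimethoxyphenyl]chroman-4-one | COc1cc([C@@H]2CC(=O)c3c(O)cc(O)cc3O2)cc(OC)c1O[C@H](CO)[C@H](O)c1ccc(O)cc1 | target

Total step count: 11
Longest linear sequence: 9 steps (steps 1 to 6, then 9, 10 and 11)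

**Steps most likely to fail**

Step 9. The electron-rich 5,7-dialkoxychromone may insert slowly, so that the aryl–rhodium species is lost to protodeboronation, or face selectivity at C2 may be poor. The fallback makes the C2–O1 bond last instead of C2–C1'. It sets out from bromide 13 and acetophenone 18 and returns at 21. Bromine–lithium exchange on 13 (n-BuLi, THF, −78 °C) and formylation with DMF should give 4-{[(1R,2R)-1-[4-(benzyloxy)phenyl]-1,3-bis(tert-butyldimethylsilyloxy)propan-2-yl]oxy}-3,5-dimethoxybenzaldehyde F1. Claisen–Schmidt condensation of this aldehyde with 18 (KOH, EtOH/THF, rt) should give the (E)-2'-hydroxy-4',6'-bis(benzyloxy)chalcone F2. Intramolecular oxa-Michael closure (NaOAc, EtOH, reflux) then gives 21 together with its C2 epimer, which is a diastereomer and is removed by preparative HPLC; a cinchona-thiourea catalyst may be used to bias the closure towards 2S.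

Step 11. Over-reduction is the risk: once ring D is debenzylated, the C7 hydroxyl can be lost through a quinone methide or by direct benzylic C–O hydrogenolysis. The fallback reverses the order of deprotection. It sets out from 21 and returns at 23. Hydrogenolysis of 21 (H2, Pd/C, EtOAc) with both silyl ethers in place, so that the bulky C7 silyl ether shields the benzylic position, should give (2S)-2-[4-{[(1R,2R)-1,3-bis(tert-butyldimethylsilyloxy)-1-(4-hydroxyphenyl)propan-2-yl]oxy}-3,5-dimethoxyphenyl]-5,7-dihydroxychroman-4-one F3. HF·pyridine in pyridine/THF then removes the silyl groups under non-basic conditions to give 23.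

Step 6. Incomplete exchange, metalation or rearrangement at the benzyl ethers, or protodeboronation of the electron-rich boronic acid during acidic work-up may occur. The fallback replaces the organolithium by a palladium-catalysed borylation. It sets out from 13 and returns at 16. Miyaura borylation of 13 (PdCl2(dppf), B2pin2, KOAc, dioxane, 85 °C) should give the chromatographable 2-aryl-4,4,5,5-tetramethyl-1,3,2-dioxaborolane (pinacol boronate) F4. Oxidative removal of the pinacol (NaIO4, NH4OAc, acetone/H2O, rt) then gives 16; the pinacol ester could also be used directly in step 9.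

**Further compounds**

F1 | step 9 | 4-{[(1R,2R)-1-[4-(benzyloxy)phenyl]-1,3-bis(tert-butyldimethylsilyloxy)propan-2-yl]oxy}-3,5-dimethoxybenzaldehyde | COc1cc(C=O)cc(OC)c1O[C@H](CO[Si](C)(C)C(C)(C)C)[C@H](O[Si](C)(C)C(C)(C)C)c1ccc(OCc2ccccc2)cc1
F2 | step 9 | (E)-1-[2,4-bis(benzyloxy)-6-hydroxyphenyl]-3-[4-{[(1R,2R)-1-[4-(benzyloxy)phenyl]-1,3-bis(tert-butyldimethylsilyloxy)propan-2-yl]oxy}-3,5-dimethoxyphenyl]prop-2-en-1-one | COc1cc(/C=C/C(=O)c2c(O)cc(OCc3ccccc3)cc2OCc2ccccc2)cc(OC)c1O[C@H](CO[Si](C)(C)C(C)(C)C)[C@H](O[Si](C)(C)C(C)(C)C)c1ccc(OCc2ccccc2)cc1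
F3 | step 11 | (2S)-2-[4-{[(1R,2R)-1,3-bis(tert-butyldimethylsilyloxy)-1-(4-hydroxyphenyl)propan-2-yl]oxy}-3,5-dimethoxyphenyl]-5,7-dihydroxychroman-4-one | COc1cc([C@@H]2CC(=O)c3c(O)cc(O)cc3O2)cc(OC)c1O[C@H](CO[Si](C)(C)C(C)(C)C)[C@H](O[Si](C)(C)C(C)(C)C)c1ccc(O)cc1
F4 | step 6 | 2-[4-{[(1R,2R)-1-[4-(benzyloxy)phenyl]-1,3-bis(tert-butyldimethylsilyloxy)propan-2-yl]oxy}-3,5-dimethoxyphenyl]-4,4,5,5-tetramethyl-1,3,2-dioxaborolane | COc1cc(B2OC(C)(C)C(C)(C)O2)cc(OC)c1O[C@H](CO[Si](C)(C)C(C)(C)C)[C@H](O[Si](C)(C)C(C)(C)C)c1ccc(OCc2ccccc2)cc1
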